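The flavone is cut through ring C at two bonds, C4–C4a and O1–C2. This separates a ring A phenol from a C4–C3–C2 keto ester that already carries the 3-methoxy group and ring B. The feature exploited is that ring A bears oxygen on C5, C6, C7, C8 and C8a, leaving C4a as its only carbon-substituted atom. The matching 2,3,4,5-tetramethoxyphenol therefore has a single ring C–H, ortho to its hydroxyl, and no regioisomer can arise. One acid-free thermal condensation with methyl 2-methoxy-3-(4-methoxyphenyl)-3-oxopropanoate makes both bonds and closes the pyranone, giving the 5-O-methyl ether of the target. Chelation-directed cleavage of that one ether ends the route.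

Key step: step 4

Remark on stereochemistry: the target has no stereocentre, stereoaxis or configured double bond, so it is one achiral compound. The only stereocentre met on the way, the α-carbon of the keto ester, is enolisable, is used racemic and disappears in the key step.

Remark on supply: 1,2,3,4-tetramethoxybenzene, methyl methoxyacetate and 4-methoxybenzoyl chloride are taken as catalogue chemicals.

Remark on design:
- The keto ester is kept as its methyl ester because methanol leaves the melt at once. A tert-butyl ester would fragment to isobutene and a β-keto acid that decarboxylates.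
- The keto ester is the cheaper partner and is used in excess, because the water released on ring closure can destroy part of it.

Step 1
Reactants: 1 1,2,3,4-tetramethoxybenzene
Product: 3 2,3,4,5-tetramethoxybenzaldehyde, via aryl iminium chloride 2 (not isolated)
Conditions: POCl3 (1.5 equiv), DMF, 0 → 85 °C; then ice/H2O
Reagents that add atoms: N,N-dimethylformamide, CN(C)C=O (formyl carbon); water, O (aldehyde oxygen)
Why: Vilsmeier–Haack formylation, in which the chloroiminium ion attacks one of the two equivalent ring C–H positions (each ortho and para to methoxy donors) and the deactivating iminium group of 2 prevents a second substitution before water releases the aldehyde.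

Step 2
Reactants: 3 2,3,4,5-tetramethoxybenzaldehyde
Product: 5 2,3,4,5-tetramethoxyphenol, via aryl formate 4 (not isolated)
Conditions: mCPBA (1.2 equiv), CH2Cl2, 0 °C → rt; aq Na2SO3/NaHCO3 wash; then MeOH, cat. HCl, N2, rt
Reagents that add atoms: mCPBA (3-chloroperoxybenzoic acid), OOC(=O)c1cccc(Cl)c1
Why: Baeyer–Villiger (Dakin-type) oxidation, in which the electron-rich aryl group with ortho and para methoxy donors migrates in the Criegee adduct in preference to hydride, and removal of the peracid before the acid-catalysed methanolysis of 4 keeps the oxidisable phenol away from oxidant and base.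

Step 3
Reactants: 6 methyl methoxyacetate; 7 4-methoxybenzoyl chloride
Product: 9 methyl 2-methoxy-3-(4-methoxyphenyl)-3-oxopropanoate (racemic), via lithium enolate 8 (not isolated)
Conditions: 6 (2.1 equiv), LDA (2.1 equiv), THF, −78 °C; then 7 (1.0 equiv), −78 → −20 °C; 1 M HCl
Reagents that add atoms: none
Why: Crossed Claisen-type C-acylation of a chelated lithium glycolate enolate by a non-enolisable aroyl chloride, in which the second equivalent of 8 deprotonates the more acidic product as it forms and so blocks double acylation, while the new stereocentre is configurationally labile and 9 is obtained racemic.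

Step 4
Reactants: 5 2,3,4,5-tetramethoxyphenol; 9 methyl 2-methoxy-3-(4-methoxyphenyl)-3-oxopropanoate
Product: 12 3,5,6,7,8,4'-hexamethoxyflavone, via aroylketene 10 (not isolated), via 2-hydroxyaryl 1,3-diketone 11 (not isolated)
Conditions: neat melt, 9 (2 equiv, two portions), N2 sweep, 240–250 °C (bath or µW), MeOH and H2O distilled out
Reagents that add atoms: none
Why: Mentzer-type thermal chromone synthesis (the acid-free relative of the Simonis reaction): above about 200 °C the enol of 9 expels methanol to give aroylketene 10, whose capture at the phenol oxygen is reversible at this temperature whereas attack by ring carbon C6 of 5 is not, so the material should drain into the hydrogen-bonded diketone 11 and the C4–C4a bond is made. The free hydroxyl of 11 then adds to the anisoyl carbonyl in a 6-exo-trig closure (O1–C2 bond), and loss of water aromatises the new ring to the 4-pyranone, the only ring formed. Site selectivity on ring A is secured by the substrate, since C6 of 5 is its one C–H and has the same ortho, ortho, para oxygen donor pattern as the reacting carbon of phloroglucinol, the standard substrate of this reaction. Chromone over coumarin selectivity is secured by the absence of acid, by the low electrophilicity of the p-anisoyl ketone and by the α-methoxy branch, all of which slow Pechmann-type ring attack at the ketone. No stereocentre is created, and the labile one of 9 becomes the sp2 carbon C3. The excess of 9 and the gas sweep that carries off methanol and water limit retro-Claisen cleavage, hydrolysis and decarboxylation of the keto ester.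

Step 5
Reactants: 12 3,5,6,7,8,4'-hexamethoxyflavone
Product: 14 5-hydroxyauranetin (5-hydroxy-3,6,7,8,4'-pentamethoxyflavone), via dichloroboron chelate 13 (not isolated)
Conditions: BCl3 (1.2 equiv, 1 M in CH2Cl2), CH2Cl2, −78 → 0 °C; then 1 M aq HCl, rt
Reagents that add atoms: none
Why: Chelation-controlled Lewis acid ether cleavage, in which boron ties the C4 carbonyl to the peri 5-methoxy oxygen in a six-membered chelate, chloride removes that methyl group by SN2 attack, and with about one equivalent at low temperature the 3-methoxy group (only a strained five-membered chelate) and the unchelated 6-, 7-, 8- and 4'-ethers should stay intact.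

Compound list
1 | 1,2,3,4-tetramethoxybenzene | COc1ccc(OC)c(OC)c1OC | starting material
2 | N,N-dimethyl(2,3,4,5-tetramethoxybenzylidene)iminium chloride | COc1cc(C=[N+](C)C)c(OC)c(OC)c1OC.[Cl-] | intermediate
3 | 2,3,4,5-tetramethoxybenzaldehyde | COc1cc(C=O)c(OC)c(OC)c1OC | intermediate
4 | 2,3,4,5-tetramethoxyphenyl formate | COc1cc(OC=O)c(OC)c(OC)c1OC | intermediate
5 | 2,3,4,5-tetramethoxyphenol | COc1cc(O)c(OC)c(OC)c1OC | intermediate
6 | methyl methoxyacetate | COCC(=O)OC | starting material
7 | 4-methoxybenzoyl chloride | COc1ccc(C(=O)Cl)cc1 | starting material
8 | lithium enolate of methyl methoxyacetate (lithium 1,2-dimethoxyethenolate, geometry of no consequence) | COC=C([O-])OC.[Li+] | intermediate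
9 | methyl 2-methoxy-3-(4-methoxyphenyl)-3-oxopropanoate (racemic, enolisable stereocentre) | COC(=O)C(OC)C(=O)c1ccc(OC)cc1 | intermediate
10 | 2-methoxy-3-(4-methoxyphenyl)-3-oxoprop-1-en-1-one (α-methoxy aroylketene) | COC(=C=O)C(=O)c1ccc(OC)cc1 | intermediate
11 | 1-(2-hydroxy-3,4,5,6-tetramethoxyphenyl)-2-methoxy-3-(4-methoxyphenyl)propane-1,3-dione (racemic, enolisable) | COc1ccc(cc1)C(=O)C(OC)C(=O)c1c(O)c(OC)c(OC)c(OC)c1OC | intermediate
12 | 3,5,6,7,8,4'-hexamethoxyflavone | COc1ccc(-c2oc3c(OC)c(OC)c(OC)c(OC)c3c(=O)c2OC)cc1 | intermediate
13 | 5-(dichloroboryloxy)-3,6,7,8,4'-pentamethoxyflavone (boron also bound to the C4 carbonyl oxygen) | COc1ccc(-c2oc3c(OC)c(OC)c(OC)c(OB(Cl)Cl)c3c(=O)c2OC)cc1 | intermediate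
14 | 5-hydroxyauranetin (5-hydroxy-3,6,7,8,4'-pentamethoxyflavone, achiral) | COc1ccc(-c2oc3c(OC)c(OC)c(OC)c(O)c3c(=O)c2OC)cc1 | target

Total step count: 5.
Longest linear sequence: 4 steps (1 → 3 → 5 → 12 → 14). Step 3 is a one-step side branch.

Steps most likely to fail

1. Step 4.
- Risk: with a monohydric phenol, ring C-acylation may be slower than the other fates of the ketene. These are reversible O-acylation, self-dimerisation, and hydrolysis followed by decarboxylation. Conversion could then stall or the melt could darken.
- Fallback: a stepwise Baker–Venkataraman assembly of the same two bonds. It sets out from 5 and returns at 11, and from there to 12.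
- Phenol 5 is treated with methoxyacetyl chloride and BF3·OEt2 (O-acylation followed by Fries shift to the one free ring carbon). This should give 1-(2-hydroxy-3,4,5,6-tetramethoxyphenyl)-2-methoxyethan-1-one F1.
- Esterification of its hydroxyl with 7 in pyridine gives 2-(methoxyacetyl)-3,4,5,6-tetramethoxyphenyl 4-methoxybenzoate F2.
- KOH in pyridine, or LiHMDS in THF, then moves the aroyl group from oxygen to the α-carbon. This delivers diketone 11, now as an isolated compound, and catalytic H2SO4 in AcOH closes it to 12.

2. Step 5.
- Risk: discrimination between the two ethers that flank the carbonyl (5-O and 3-O) may be lost. Cleavage may also continue at the 6-O next to the boron phenolate if the Lewis acid is in excess or the mixture warms.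
- Fallback: it sets out from 12 and returns at 14, and it turns the likely over-reaction into the plan.
- Both carbonyl-flanking ethers are cleaved on purpose with AlBr3 in MeCN to give 3,5-dihydroxy-6,7,8,4'-tetramethoxyflavone F3.
- One equivalent of MeI with K2CO3 in acetone then methylates only the 3-hydroxyl. The 5-hydroxyl is held in a strong hydrogen bond to the C4 carbonyl and is the least reactive hydroxyl of a flavonol.

3. Step 3.
- Risk: O-acylation of the enolate, a second acylation of the product enolate, or self-condensation of the glycolate ester may compete with the wanted C-acylation.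
- Fallback: it sets out from 6 (through enolate 8) and returns at 9. It replaces acylation by aldol addition and oxidation.
- Enolate 8 is added to 4-methoxybenzaldehyde at −78 °C to give methyl 3-hydroxy-2-methoxy-3-(4-methoxyphenyl)propanoate F4. This is a racemic mixture of diastereomers, which does not matter here.
- Dess–Martin periodinane in CH2Cl2 oxidises the activated benzylic alcohol to 9.

Further compounds
F1 | step 4 | 1-(2-hydroxy-3,4,5,6-tetramethoxyphenyl)-2-methoxyethan-1-one | COCC(=O)c1c(O)c(OC)c(OC)c(OC)c1OC
F2 | step 4 | 2-(methoxyacetyl)-3,4,5,6-tetramethoxyphenyl 4-methoxybenzoate | COCC(=O)c1c(OC(=O)c2ccc(OC)cc2)c(OC)c(OC)c(OC)c1OC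
F3 | step 5 | 3,5-dihydroxy-6,7,8,4'-tetramethoxyflavone | COc1ccc(-c2oc3c(OC)c(OC)c(OC)c(O)c3c(=O)c2O)cc1
F4 | step 3 | methyl 3-hydroxy-2-methoxy-3-(4-methoxyphenyl)propanoate (racemic diastereomer mixture) | COC(=O)C(OC)C(O)c1ccc(OC)cc1
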